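**Prosogerin D by a diene plus diynone route: ring A from two open chains, ring C by amine-mediated closure**

- Cuts: O1–C2 (ring C) first; then C5–C6 and C4a–C8a, which opens ring A into two acyclic partners; then C4–C4a and C3–C4 of the remaining aryl penta-1,4-diyn-3-one.
- Enabling feature: ring A holds its three oxygens in a 1,3,4 pattern (O1 on C8a, hydroxyl on C7, methyl ether on C6) next to the acyl-bearing C4a. That is the oxygen pattern of a 4-methoxy-3-oxobutanoate (C8a–C8–C7–C6) added across an alkynyl ketone (C5–C4a–C4), so each oxygen arrives in its final form.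
- Forward: ring B is bought as 3,4,5-trimethoxyphenylacetylene; formylation, ethynyl Grignard addition and oxidation give the diynone (C5–C4a–C4–C3–C2), and the keto ester is turned into its bis-silyl dienol ether.
- Ring order: ring A forms first by (4+2) cycloaddition at the terminal alkyne and aromatisation with loss of methanol; ring C forms last by 6-endo closure of the C8a hydroxyl onto the remaining aryl ynone.
- Stereochemistry: the target has no stereocentre and no stereogenic double bond. The carbinol centre of the diynol and the two sp3 carbons of the cycloadduct are erased; only the C3=C4 geometry of the diene (methoxy on the outside) has to be right.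

Key step: step 6

Assumption: ring atoms carry flavone numbering (O1, C2–C4, C4a, C5–C8, C8a) in all precursors; the geometries drawn for silyl enol ether 11 and for the ketene acetal end of diene 13 are the expected ones and do not affect the product.

**Step 1**
Reactants: 1 5-ethynyl-1,2,3-trimethoxybenzene; 2 N,N-dimethylformamide
Product: 5 3-(3,4,5-trimethoxyphenyl)prop-2-ynal, via lithium acetylide 3 (not isolated), via lithium hemiaminal alkoxide 4 (not isolated)
Conditions: n-BuLi (1.05 equiv), THF, −78 °C; 2 (2 equiv), −78 → 0 °C; reverse quench into cold aq KH2PO4/MTBE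
Reagents that add atoms: none
Why: Bouveault-type formylation of a lithium acetylide with DMF is standard for aryl propynals, and the reverse quench into phosphate buffer keeps the released dimethylamine protonated so that it cannot add to the ynal.

**Step 2**
Reactants: 5 3-(3,4,5-trimethoxyphenyl)prop-2-ynal; 6 ethynylmagnesium bromide
Product: 8 1-(3,4,5-trimethoxyphenyl)penta-1,4-diyn-3-ol (racemic), via bromomagnesium alkoxide 7 (not isolated)
Conditions: 6 (0.5 M in THF, 1.2 equiv), THF, −78 → 0 °C; sat. aq NH4Cl
Reagents that add atoms: none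
Why: Grignard 1,2-addition of an alkynyl nucleophile to an ynal is fast at low temperature and should outrun conjugate addition; the new carbinol centre is racemic and is removed in step 3.

**Step 3**
Reactants: 8 1-(3,4,5-trimethoxyphenyl)penta-1,4-diyn-3-ol
Product: 9 1-(3,4,5-trimethoxyphenyl)penta-1,4-diyn-3-one
Conditions: activated MnO2 (excess), CH2Cl2, 0 °C → rt; filtration through Celite; solvent exchanged for toluene below 20 °C, solution used at once
Reagents that add atoms: none
Why: MnO2 oxidation of a doubly propargylic alcohol proceeds under neutral heterogeneous conditions with filtration as the only work-up, which suits an electrophilic terminal diynone that is not stored.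

**Step 4**
Reactants: 10 methyl 4-methoxy-3-oxobutanoate (methyl 4-methoxyacetoacetate)
Product: 11 methyl (E)-4-methoxy-3-(trimethylsilyloxy)but-2-enoate
Conditions: Me3SiCl (1.5 equiv), Et3N (1.5 equiv), toluene, rt; filtration under argon, distillation
Reagents that add atoms: chlorotrimethylsilane, C[Si](C)(C)Cl
Why: O-silylation of the enol of a β-keto ester with Me3SiCl and Et3N is the usual first stage towards 1,3-bis(silyloxy)dienes; the E isomer is expected to predominate, and either geometry can be deprotonated at C4 in step 5.

**Step 5**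
Reactants: 11 methyl (E)-4-methoxy-3-(trimethylsilyloxy)but-2-enoate
Product: 13 (1Z,3Z)-1,4-dimethoxy-1,3-bis(trimethylsilyloxy)buta-1,3-diene, via lithium dienolate 12 (not isolated)
Conditions: LiN(iPr)2 (1.2 equiv), THF, −78 °C; Me3SiCl (1.3 equiv), −78 °C → rt; pentane, filtration under argon, used crude
Reagents that add atoms: chlorotrimethylsilane, C[Si](C)(C)Cl
Why: vinylogous (γ) deprotonation of the silyloxy enoate and O-silylation of the extended enolate is the established second stage to such dienes; 1,3-allylic strain towards the ester-bearing carbon, helped by lithium bridging of the methoxy and silyloxy oxygens, should place the C4 methoxy group cis to the C3 silyloxy group, that is, outside in the s-cis diene.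

**Step 6**
Reactants: 9 1-(3,4,5-trimethoxyphenyl)penta-1,4-diyn-3-one; 13 (1Z,3Z)-1,4-dimethoxy-1,3-bis(trimethylsilyloxy)buta-1,3-diene
Product: 15 1-(2,4-dihydroxy-5-methoxyphenyl)-3-(3,4,5-trimethoxyphenyl)prop-2-yn-1-one, via cyclohexa-1,4-diene cycloadduct 14 (not isolated)
Conditions: 13 (1.3 equiv), toluene, −78 °C → rt; then MeOH, p-TsOH (cat.), 0 °C → rt
Reagents that add atoms: none
Why: Carbon 4 of the diene (the methoxy-bearing terminus, future C6) is its most nucleophilic site and attacks the unsubstituted alkyne carbon of 9 (future C5), while the ketene acetal carbon (future C8a) joins the carbon next to the carbonyl (future C4a); the two bonds form either in one asynchronous event or by Mukaiyama–Michael addition followed by closure of the allenolate onto the oxocarbenium carbon, and both paths give cyclohexa-1,4-diene 14. The closest known reaction type is the Diels–Alder reaction and aromatisation of 1-alkoxy-1,3-bis(silyloxy)buta-1,3-dienes with acetylenic ketones and esters to give resorcinol derivatives. Ring A is closed in the (4+2) mode from two open-chain partners; in acidic methanol the silyl ethers are cleaved, the C8a hemiketal expels methanol and the resulting dienone tautomerises, so C8a and C7 emerge as free hydroxyls and the C6 methyl ether is untouched. The two sp3 carbons of 14 (C6 and C8a) form without control and disappear on aromatisation, so no stereochemical element has to be steered. Regiochemistry is secured because the three donor oxygens on diene carbons 1 and 3 outweigh the single methoxy group on carbon 4; site selectivity is secured because the terminal alkyne is unhindered and more electrophilic than the alkyne conjugated to the electron-rich trimethoxyphenyl ring.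

**Step 7**
Reactants: 15 1-(2,4-dihydroxy-5-methoxyphenyl)-3-(3,4,5-trimethoxyphenyl)prop-2-yn-1-one
Product: 17 Prosogerin D (7-hydroxy-6-methoxy-2-(3,4,5-trimethoxyphenyl)-4H-chromen-4-one), via diethylamino enone 16 (not isolated)
Conditions: Et2NH (5 equiv), EtOH, rt → 60 °C
Reagents that add atoms: none
Why: diethylamine adds to the aryl ynone to give β-amino enone 16, and the C8a hydroxyl then displaces the amine at C2 by intramolecular oxa-Michael addition–elimination, which can only form the six-membered pyranone (net 6-endo closure) and so should avoid the 5-exo aurone pathway of plain base-mediated cyclisation.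

**Compound list**

1 | 5-ethynyl-1,2,3-trimethoxybenzene | C#Cc1cc(OC)c(OC)c(OC)c1 | starting material
2 | N,N-dimethylformamide | CN(C)C=O | starting material
3 | lithium (3,4,5-trimethoxyphenyl)acetylide | [Li]C#Cc1cc(OC)c(OC)c(OC)c1 | intermediate (not isolated)
4 | lithium 1-(dimethylamino)-3-(3,4,5-trimethoxyphenyl)prop-2-yn-1-olate, racemic | CN(C)C(O[Li])C#Cc1cc(OC)c(OC)c(OC)c1 | intermediate (not isolated)
5 | 3-(3,4,5-trimethoxyphenyl)prop-2-ynal | O=CC#Cc1cc(OC)c(OC)c(OC)c1 | intermediate
6 | ethynylmagnesium bromide | C#C[Mg]Br | starting material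
7 | bromomagnesium 1-(3,4,5-trimethoxyphenyl)penta-1,4-diyn-3-olate, racemic | C#CC(O[Mg]Br)C#Cc1cc(OC)c(OC)c(OC)c1 | intermediate (not isolated)
8 | 1-(3,4,5-trimethoxyphenyl)penta-1,4-diyn-3-ol, racemic | C#CC(O)C#Cc1cc(OC)c(OC)c(OC)c1 | intermediate
9 | 1-(3,4,5-trimethoxyphenyl)penta-1,4-diyn-3-one | C#CC(=O)C#Cc1cc(OC)c(OC)c(OC)c1 | intermediate
10 | methyl 4-methoxy-3-oxobutanoate | COCC(=O)CC(=O)OC | starting material
11 | methyl (E)-4-methoxy-3-(trimethylsilyloxy)but-2-enoate | COC/C(O[Si](C)(C)C)=C\C(=O)OC | intermediate
12 | lithium (1E,3Z)-1,4-dimethoxy-3-(trimethylsilyloxy)buta-1,3-dien-1-olate (OLi cis to C3; C4 methoxy cis to the C3 silyloxy group) | CO/C=C(O[Si](C)(C)C)/C=C(OC)\O[Li] | intermediate (not isolated)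
13 | (1Z,3Z)-1,4-dimethoxy-1,3-bis(trimethylsilyloxy)buta-1,3-diene (C4 methoxy cis to the C3 silyloxy group) | CO/C=C(O[Si](C)(C)C)/C=C(OC)\O[Si](C)(C)C | intermediate
14 | 1-[3,6-dimethoxy-4,6-bis(trimethylsilyloxy)cyclohexa-1,4-dien-1-yl]-3-(3,4,5-trimethoxyphenyl)prop-2-yn-1-one, mixture of diastereomers | COC1C=C(C(=O)C#Cc2cc(OC)c(OC)c(OC)c2)C(OC)(O[Si](C)(C)C)C=C1O[Si](C)(C)C | intermediate (not isolated)
15 | 1-(2,4-dihydroxy-5-methoxyphenyl)-3-(3,4,5-trimethoxyphenyl)prop-2-yn-1-one | COc1cc(C(=O)C#Cc2cc(OC)c(OC)c(OC)c2)c(O)cc1O | intermediate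
16 | (E)-3-(diethylamino)-1-(2,4-dihydroxy-5-methoxyphenyl)-3-(3,4,5-trimethoxyphenyl)prop-2-en-1-one | CCN(CC)/C(=C/C(=O)c1cc(OC)c(O)cc1O)c1cc(OC)c(OC)c(OC)c1 | intermediate (not isolated)
17 | Prosogerin D, 7-hydroxy-6-methoxy-2-(3,4,5-trimethoxyphenyl)-4H-chromen-4-one | COc1cc2c(=O)cc(-c3cc(OC)c(OC)c(OC)c3)oc2cc1O | target

**Step count**

Total: 7 steps. Longest linear sequence: 5 steps (steps 1, 2, 3, 6, 7 from alkyne 1); the diene branch (steps 4 and 5) joins at step 6.

**Steps most likely to fail**

1. Step 6. The diynone may oligomerise, or be attacked at the aryl-substituted alkyne or at the carbonyl group, faster than the desired cycloaddition occurs. The first carbon–carbon bond may also form without ring closure, so that no arene results. The fallback takes ring A from a purchased arene; it sets out from alkyne 1 (lithiated to acetylide 3 as in step 1) and comes back to the route at 15. Commercial 2,4-dihydroxy-5-methoxybenzaldehyde is protected with MOMCl and iPr2NEt in CH2Cl2 to give 5-methoxy-2,4-bis(methoxymethoxy)benzaldehyde F1. Addition of acetylide 3 in THF at −78 °C should give 1-[5-methoxy-2,4-bis(methoxymethoxy)phenyl]-3-(3,4,5-trimethoxyphenyl)prop-2-yn-1-ol F2. MnO2 in CH2Cl2 oxidises this to 1-[5-methoxy-2,4-bis(methoxymethoxy)phenyl]-3-(3,4,5-trimethoxyphenyl)prop-2-yn-1-one F3. HCl in MeOH then removes both acetals and delivers 15, which continues with step 7.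

2. Step 3. The terminal diynone may be consumed by conjugate addition and oligomerisation on the oxidant surface or during concentration. The fallback carries the terminal alkyne in C-silylated form through the oxidation; it sets out from aldehyde 5 and comes back at 9. Lithium (trimethylsilyl)acetylide (from ethynyltrimethylsilane and n-BuLi, THF, −78 °C) adds to 5 to give 1-(3,4,5-trimethoxyphenyl)-5-(trimethylsilyl)penta-1,4-diyn-3-ol F4. MnO2 oxidation gives 1-(3,4,5-trimethoxyphenyl)-5-(trimethylsilyl)penta-1,4-diyn-3-one F5, which should be storable. Na2B4O7 in aqueous MeOH at rt removes the alkynyl silyl group just before the cycloaddition; 9 is extracted into toluene, dried and used as a solution in step 6.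

3. Step 7. The amine may deprotonate the phenols, which slows conjugate addition of the amine to the now electron-rich ynone and lets the C8a phenoxide attack the alkyne directly in the 5-exo mode. The fallback masks the phenols until the alkyne has been converted; it sets out from 15 and comes back at 17. TBSCl and imidazole in DMF give 1-[2,4-bis(tert-butyldimethylsilyloxy)-5-methoxyphenyl]-3-(3,4,5-trimethoxyphenyl)prop-2-yn-1-one F6. Et2NH in EtOH at rt adds to this neutral ynone to give (E)-1-[2,4-bis(tert-butyldimethylsilyloxy)-5-methoxyphenyl]-3-(diethylamino)-3-(3,4,5-trimethoxyphenyl)prop-2-en-1-one F7. Bu4NF in THF then cleaves both silyl ethers; the freed C8a phenoxide meets an enaminone with no alkyne left, displaces diethylamine at C2 and gives 17.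

**Further compounds**

F1 | step 6 | 5-methoxy-2,4-bis(methoxymethoxy)benzaldehyde | COCOc1cc(OCOC)c(OC)cc1C=O
F2 | step 6 | 1-[5-methoxy-2,4-bis(methoxymethoxy)phenyl]-3-(3,4,5-trimethoxyphenyl)prop-2-yn-1-ol, racemic | COCOc1cc(OCOC)c(OC)cc1C(O)C#Cc1cc(OC)c(OC)c(OC)c1
F3 | step 6 | 1-[5-methoxy-2,4-bis(methoxymethoxy)phenyl]-3-(3,4,5-trimethoxyphenyl)prop-2-yn-1-one | COCOc1cc(OCOC)c(OC)cc1C(=O)C#Cc1cc(OC)c(OC)c(OC)c1
F4 | step 3 | 1-(3,4,5-trimethoxyphenyl)-5-(trimethylsilyl)penta-1,4-diyn-3-ol, racemic | C[Si](C)(C)C#CC(O)C#Cc1cc(OC)c(OC)c(OC)c1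
F5 | step 3 | 1-(3,4,5-trimethoxyphenyl)-5-(trimethylsilyl)penta-1,4-diyn-3-one | C[Si](C)(C)C#CC(=O)C#Cc1cc(OC)c(OC)c(OC)c1
F6 | step 7 | 1-[2,4-bis(tert-butyldimethylsilyloxy)-5-methoxyphenyl]-3-(3,4,5-trimethoxyphenyl)prop-2-yn-1-one | COc1cc(C(=O)C#Cc2cc(OC)c(OC)c(OC)c2)c(O[Si](C)(C)C(C)(C)C)cc1O[Si](C)(C)C(C)(C)C
F7 | step 7 | (E)-1-[2,4-bis(tert-butyldimethylsilyloxy)-5-methoxyphenyl]-3-(diethylamino)-3-(3,4,5-trimethoxyphenyl)prop-2-en-1-one | CCN(CC)/C(=C/C(=O)c1cc(OC)c(O[Si](C)(C)C(C)(C)C)cc1O[Si](C)(C)C(C)(C)C)c1cc(OC)c(OC)c(OC)c1
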